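## The problem

Compound 18 is a 2,2-dimethylchroman. Benzene ring A is fused through C4a–C8a to dihydropyran ring B and is substituted at every position except C6: an E-styryl group at C5, a free hydroxyl at C7 and a prenyl group at C8. The only stereocenter is the secondary carbinol C3 (R), set between the quaternary C2 and the benzylic methylene C4. No other element in the molecule can relay chirality to it, so it has to come from a catalyst, a reagent or a chiral building block; once set it has no easy epimerisation path. O1 is flanked by two five-carbon units of prenyl type: the intact prenyl group on C8 and the cyclised, oxygenated C4–C3–C2(CH3)2 unit on C4a. A synthesis must tell them apart, which rules out a late epoxidation and cyclisation of a doubly prenylated phenol. The two phenolic oxygens, O1 and the C7 hydroxyl, are meta to each other on either side of C8 and must also be differentiated. The prenyl alkene closes onto a neighbouring phenol under acid and is epoxidised by electrophilic oxidants. Together with the E-stilbene and the electron-rich ring, it excludes strong acid, hydrogenation and unselective oxidants, above all late in the route. The enabling feature is that O1, C8a, C4a and C4 are the four atoms of an ortho-quinone methide heterodiene with C4 an unsubstituted methylene. C2–C3 is a two-carbon alkene unit whose gem-dimethyl end can carry positive charge and whose C3 oxygen can be stood in for by boron. Ring B is therefore the footprint of an oxa-[4+2] cycloaddition that forms O1–C2 and C3–C4 and creates C3.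

## Retrosynthesis

**18 to 16.** The C7 silyl ether of 17 is a last-step protecting group. The C3–O bond of 17 is traced back to the C3–B bond of boronate 16, because oxidation of a secondary boronate goes with retention. Boron is preferred to oxygen at C3 because it reverses the polarity of the alkene partner: an enol ether would join its oxygen-bearing carbon to O1 and give a 2-alkoxy-3,3-dimethylchroman. The forward steps only need a mild oxidant that leaves two alkenes and an aryl silyl ether alone.

**16 to 13 and 14.** Cutting O1–C2 and C3–C4 together removes ring B and the stereocenter in one operation. It leaves salicyl alcohol 13, which acts through quinone methide 15, and the commercial alkenylboronate 14. Two neighbouring cuts were weighed. Cutting O1–C2 alone (phenol onto an epoxidised C4a prenyl group) cannot distinguish that group from the C8 prenyl group. Cutting C4–C4a (Friedel–Crafts closure) needs a chiral side chain already on O1. The forward reaction must control which face of the alkene bonds to C4, must place C2 on oxygen, and must close the ring faster than boron is lost.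

**13 to 11.** The benzylic alcohol of 13 comes from aldehyde 12 by hydride reduction. The silyl ether of 12 comes from dihydroxy aldehyde 11. The cut is chosen because the aldehyde itself differentiates the two phenols: the C8a hydroxyl is tied up in a hydrogen bond to the carbonyl and is flanked on both sides, while the C7 hydroxyl is free and more acidic. A bulky triisopropylsilyl group is chosen because it also shields C6 in the key step.

**11 to 10.** The C4a–CHO bond is cut to give resorcinol 10. In 10 the two open ring positions are equivalent by symmetry and each is ortho to one hydroxyl and para to the other, so regiochemistry is not in question. The forward reaction must be non-acidic and must stop at monoformylation.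

**10 to 7 and 8.** Removing the two methoxymethyl groups (9) and cutting the stilbene double bond gives aldehyde 7 and commercial phosphonate 8. The olefination is reliably E-selective and puts the unfunctionalised phenyl ring in last.

**7 to 3 and 4.** Aldehyde 7 comes from alcohol 6. The aryl–prenyl bond of 6 is cut to give benzylic alcohol 3 and prenyl bromide 4, joined through dilithio species 5. The position between the two methoxymethyl ethers is the one both groups direct to, so the prenyl group is placed at C8 with no isomer problem. Direct C-prenylation of a free resorcinol would not achieve this.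

**3 to 1.** Alcohol 3 comes from ester 2 by reduction, and 2 from commercial methyl 3,5-dihydroxybenzoate 1 by acetal protection. The symmetry of 1 is kept up to compound 10.

## Roads not taken

**Alternative 1:** Ring A is built and not bought. The cuts are C5–C6 and C8–C8a, which lead to cinnamylidene lactone A2 and sulcatone A3. A2 already holds O1, C2, the silylated C3 carbinol, C4, C4a and C5 with its styryl group; A3 supplies C6, C7, C8 and the prenyl chain. In the forward step the methyl-side kinetic enolate of A3 would add to C5 of A2, the enolate at C8 would then acylate on the lactone carbonyl C8a, and acid would close O1 back onto C8a to give bicyclic enone A1.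
- Merits: C3 arrives with a defined configuration, so no new asymmetric reaction is needed, and the two five-carbon units differ by origin. In certainty of configuration this road is better than the chosen one.
- Weak points: the dienyl acceptor offers the styryl terminus (1,6-addition) as well as C5. The acylation needs the enolate at the more substituted C8 to attack a hindered lactone in competition with proton transfer and retro-Michael cleavage. A1 is two hydrogens short of the arene, and dehydrogenating it next to a prenyl group, an enol ether and a styryl-bearing sp3 carbon invites allylic oxidation and double-bond migration. A2 needs its own asymmetric sequence.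
- Comparison: the chosen plan sets against this a purchased aromatic ring that never changes oxidation level, symmetric intermediates up to 10, and a known-chemistry detour for C3.

**Alternative 2:** Ring A is assembled by a Danheiser benzannulation. The cuts are C7–C8, C8a–C4a and C6–C7, which lead to styrylcyclobutenone A5 and alkynyl ether A6. The tertiary alkoxy group of A6 carries C2 with its two methyl groups and, as an R-configured dioxolane, C3 and the future C4. Heating would open A5, add it to A6 in a [2+2] step, and after four-electron opening and six-electron closure give resorcinol monoether A4.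
- Merits: every substituent of ring A is placed by the mechanism, O1 and the C7 hydroxyl are different from the start, and C3 comes from the chiral pool. In regiocontrol of ring A and in security of configuration this road is better than the chosen one, which must formylate and silylate selectively.
- Weak points: tertiary alkyl alkynyl ethers with β-hydrogens fragment by a retro-ene path at about the temperature the cyclobutenone needs, so A6 may not survive. Ring B is still open in A4; closing C4–C4a requires unmasking the diol, activating the primary carbon and a Friedel–Crafts-type closure beside a free phenol, a prenyl group and a stilbene.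
- Comparison: the chosen plan uses two robust partners in its key step and forms ring B with C3 in one operation, two steps from 18.

**Alternative 3:** The cut is the C4a–C5 bond of ring A, with loss of water. It leads to A8, in which the intact pyran ring is an exocyclic vinylogous ester conjugated to the C7 ketone and the chain ends in the cinnamoyl carbonyl C5. Mild acid would move the enol ether double bond into the ring (C8a=C4a), C4a would add to C5 in an aldol step, and dehydration and enolisation would give arene A7, the C3 silyl ether of 18.
- Merits: it is biomimetic, ring B and C3 are fixed beforehand, no catalyst control is needed, and A7 is one deprotection from 18. After the key step it is shorter than the chosen plan.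
- Weak points: C6, between the two carbonyls, is far more acidic and nucleophilic than the C4a carbon that must react. The cinnamoyl unit offers a conjugate position as well as its carbonyl, and the C7 enol oxygen can close onto it. Acid able to move the enol ether double bond can also hydrolyse it or cyclise the prenyl group. Making A8 by C-acylation of a vinylogous ester is about as long as the whole chosen route.
- Comparison: the chosen plan accepts a riskier stereochemical step in exchange for a key step with a single reactive pair.

Key step: step 10

Assumption: the sense of asymmetric induction in step 10 cannot be derived from an established model. The catalyst enantiomer that gives the 3R boronate 16 is the one to be used, and both are equally accessible.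

## Route

Step 1
Reactants: 1 methyl 3,5-dihydroxybenzoate
Product: 2 methyl 3,5-bis(methoxymethoxy)benzoate
Conditions: MOMCl, iPr2NEt, CH2Cl2, 0 °C to rt
Reagents that add atoms: chloromethyl methyl ether, COCCl
Why: Williamson-type O-alkylation of both phenols; the acetal ethers are stable to hydride and organolithium reagents and later direct the metalation.

Step 2
Reactants: 2 methyl 3,5-bis(methoxymethoxy)benzoate
Product: 3 [3,5-bis(methoxymethoxy)phenyl]methanol
Conditions: LiAlH4, THF, 0 °C
Reagents that add atoms: none
Why: Hydride reduction of the ester to the primary alcohol; aryl methoxymethyl ethers are inert to LiAlH4.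

Step 3
Reactants: 3 [3,5-bis(methoxymethoxy)phenyl]methanol; 4 1-bromo-3-methylbut-2-ene (prenyl bromide)
Product: 6 [3,5-bis(methoxymethoxy)-4-(3-methylbut-2-en-1-yl)phenyl]methanol, via dilithio benzyl alkoxide 5 (not isolated)
Conditions: n-BuLi (2.3 equiv), TMEDA, THF, 0 °C; CuI (10 mol %), then 4, −20 °C to rt; H2O
Reagents that add atoms: none
Why: Directed ortho-metalation: after the alkoxide forms, the second equivalent of base removes the proton between the two methoxymethyl ethers, the site both acetal oxygens coordinate and acidify, and the alkoxide is the weaker director. Copper-catalysed SN2 allylation of the aryllithium with 4 then gives the linear prenyl arene.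

Step 4
Reactants: 6 [3,5-bis(methoxymethoxy)-4-(3-methylbut-2-en-1-yl)phenyl]methanol
Product: 7 3,5-bis(methoxymethoxy)-4-(3-methylbut-2-en-1-yl)benzaldehyde
Conditions: MnO2, CH2Cl2, rt
Reagents that add atoms: none
Why: Heterogeneous oxidation of a benzylic alcohol on MnO2; the neutral conditions leave the prenyl alkene and the acetals untouched and cannot over-oxidise.

Step 5
Reactants: 7 3,5-bis(methoxymethoxy)-4-(3-methylbut-2-en-1-yl)benzaldehyde; 8 diethyl benzylphosphonate
Product: 9 1,3-bis(methoxymethoxy)-2-(3-methylbut-2-en-1-yl)-5-[(E)-2-phenylethenyl]benzene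
Conditions: KOtBu, THF, 0 °C to rt
Reagents that add atoms: none
Why: Horner–Wadsworth–Emmons olefination of a non-enolisable aromatic aldehyde; reversible addition and elimination through the less crowded oxaphosphetane should give the E-stilbene.

Step 6
Reactants: 9 1,3-bis(methoxymethoxy)-2-(3-methylbut-2-en-1-yl)-5-[(E)-2-phenylethenyl]benzene
Product: 10 2-(3-methylbut-2-en-1-yl)-5-[(E)-2-phenylethenyl]benzene-1,3-diol
Conditions: TsOH·H2O (cat.), MeOH, 40 °C
Reagents that add atoms: none
Why: Acid-catalysed acetal exchange to methanol releases both phenols; catalytic sulfonic acid at mild temperature is the usual way to unmask prenylated phenols without adding the phenol to the prenyl double bond.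

Step 7
Reactants: 10 2-(3-methylbut-2-en-1-yl)-5-[(E)-2-phenylethenyl]benzene-1,3-diol
Product: 11 2,4-dihydroxy-3-(3-methylbut-2-en-1-yl)-6-[(E)-2-phenylethenyl]benzaldehyde
Conditions: MgCl2, Et3N, (CH2O)n, MeCN, 70 °C; then 1 M HCl, 0 °C
Reagents that add atoms: paraformaldehyde (as formaldehyde), C=O
Why: Magnesium-mediated ortho-formylation of a phenol (Casnati–Skattebøl): the magnesium phenoxide delivers formaldehyde to its ortho carbon and the resulting benzylic alkoxide is oxidised by a second formaldehyde through hydride transfer. The two open positions of 10 are equivalent, the base-mediated conditions spare the prenyl group, and the first formyl group deactivates the ring towards a second.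

Step 8
Reactants: 11 2,4-dihydroxy-3-(3-methylbut-2-en-1-yl)-6-[(E)-2-phenylethenyl]benzaldehyde
Product: 12 2-hydroxy-3-(3-methylbut-2-en-1-yl)-6-[(E)-2-phenylethenyl]-4-[tri(propan-2-yl)silyloxy]benzaldehyde
Conditions: TIPSCl (1.1 equiv), imidazole, DMF, 0 °C to rt
Reagents that add atoms: chlorotri(propan-2-yl)silane, CC(C)[Si](Cl)(C(C)C)C(C)C
Why: Selective silylation of the more acidic, non-chelated hydroxyl para to the aldehyde; the ortho hydroxyl is held in a hydrogen bond to the carbonyl and is flanked by the prenyl and formyl groups, so it should not react with one equivalent of a bulky silyl chloride.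

Step 9
Reactants: 12 2-hydroxy-3-(3-methylbut-2-en-1-yl)-6-[(E)-2-phenylethenyl]-4-[tri(propan-2-yl)silyloxy]benzaldehyde
Product: 13 2-(hydroxymethyl)-6-(3-methylbut-2-en-1-yl)-3-[(E)-2-phenylethenyl]-5-[tri(propan-2-yl)silyloxy]phenol
Conditions: NaBH4, THF/MeOH, 0 °C; pH 7 buffer
Reagents that add atoms: none
Why: Borohydride reduction of the salicylaldehyde to the salicyl alcohol; short reaction at 0 °C with a neutral work-up keeps the electron-rich benzylic alcohol from ionising, and the product is to be used at once.

Step 10
Reactants: 13 2-(hydroxymethyl)-6-(3-methylbut-2-en-1-yl)-3-[(E)-2-phenylethenyl]-5-[tri(propan-2-yl)silyloxy]phenol; 14 4,4,5,5-tetramethyl-2-(2-methylprop-1-en-1-yl)-1,3,2-dioxaborolane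
Product: 16 2-[(3R)-2,2-dimethyl-8-(3-methylbut-2-en-1-yl)-5-[(E)-2-phenylethenyl]-7-[tri(propan-2-yl)silyloxy]-3,4-dihydro-2H-chromen-3-yl]-4,4,5,5-tetramethyl-1,3,2-dioxaborolane, via ortho-quinone methide 15 (not isolated)
Conditions: 3,3'-bis(2,4,6-triisopropylphenyl)-1,1'-binaphthyl-2,2'-diyl hydrogen phosphate (10 mol %, the enantiomer that delivers the 3R boronate), 14 (5 equiv), 5 Å molecular sieves, toluene, 40 °C, slow addition of 13
Reagents that add atoms: none
Why: Proposed new method: the phosphoric acid ionises the primary benzylic alcohol of 13, activated by the para silyloxy group, to the hydrogen-bonded ortho-quinone methide 15; its methylene C4 is attacked by the boron-bearing carbon of 14 because this places the developing positive charge on the tertiary carbon, stabilised by two methyl groups and by hyperconjugation with the β C–B bond, and O1 then closes onto that carbon; the closest known reaction type is the chiral phosphoric acid catalysed inverse-demand oxa-[4+2] cycloaddition of ortho-quinone methides with styrenes, enol ethers and trisubstituted alkenes. Ring B is closed by an intermolecular, concerted but asynchronous [4+2] cycloaddition in which C3–C4 forms ahead of O1–C2 (in the stepwise limit, a six-membered capture of the tertiary cation by the phenolic oxygen). C3 is the only new stereocenter; because C4 is an unsubstituted methylene and C2 carries two identical methyl groups, its configuration depends only on which enantiotopic face of the alkene bonds to C4. That choice is catalyst-controlled: the phosphate is held on O1 by a hydrogen bond and its two triisopropylphenyl walls should leave one quadrant for the pinacolboryl group. The step needs regioselectivity, secured by tertiary-cation character at C2, enantioface selectivity from the catalyst, and ring closure in preference to loss of boron, for which the non-exchanging pinacol ester, the absence of free boronic acid and the dry, non-nucleophilic medium are chosen. The bulky silyl ether shields the nucleophilic C6 position, and slow addition of 13 to an excess of 14 keeps 15 from reacting with the prenyl or stilbene alkene of a second molecule.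

Step 11
Reactants: 16 2-[(3R)-2,2-dimethyl-8-(3-methylbut-2-en-1-yl)-5-[(E)-2-phenylethenyl]-7-[tri(propan-2-yl)silyloxy]-3,4-dihydro-2H-chromen-3-yl]-4,4,5,5-tetramethyl-1,3,2-dioxaborolane
Product: 17 (3R)-2,2-dimethyl-8-(3-methylbut-2-en-1-yl)-5-[(E)-2-phenylethenyl]-7-[tri(propan-2-yl)silyloxy]-3,4-dihydro-2H-chromen-3-ol
Conditions: NaBO3·4H2O, THF/H2O, rt
Reagents that add atoms: sodium perborate (NaBO3·4H2O), [Na+].[Na+].O[B-]1(O)OO[B-](O)(O)OO1
Why: Oxidation of a secondary boronic ester: the peroxo oxygen adds to boron and C3 migrates from boron to oxygen with retention, so the 3R boronate gives the 3R alcohol. The mildly basic, non-electrophilic oxidant spares both alkenes and the aryl silyl ether, and the hydroboration–oxidation of 2H-chromenes to chroman-3-ols shows that migration outruns β-elimination of the ring oxygen.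

Step 12
Reactants: 17 (3R)-2,2-dimethyl-8-(3-methylbut-2-en-1-yl)-5-[(E)-2-phenylethenyl]-7-[tri(propan-2-yl)silyloxy]-3,4-dihydro-2H-chromen-3-ol
Product: 18 (3R)-2,2-dimethyl-8-(3-methylbut-2-en-1-yl)-5-[(E)-2-phenylethenyl]-3,4-dihydro-2H-chromene-3,7-diol
Conditions: Bu4NF, AcOH, THF, 0 °C
Reagents that add atoms: none
Why: Fluoride cleavage of the aryl silyl ether, buffered with acetic acid so that the electron-rich phenoxide is protonated as it forms; the secondary alcohol, the alkenes and C3 are not affected.

## Compound list

1 | methyl 3,5-dihydroxybenzoate | COC(=O)c1cc(O)cc(O)c1 | starting material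
2 | methyl 3,5-bis(methoxymethoxy)benzoate | COCOc1cc(cc(OCOC)c1)C(=O)OC | intermediate
3 | [3,5-bis(methoxymethoxy)phenyl]methanol | COCOc1cc(CO)cc(OCOC)c1 | intermediate
4 | 1-bromo-3-methylbut-2-ene (prenyl bromide) | CC(C)=CCBr | starting material
5 | lithium [4-lithio-3,5-bis(methoxymethoxy)phenyl]methanolate | [Li]OCc1cc(OCOC)c([Li])c(OCOC)c1 | intermediate (not isolated)
6 | [3,5-bis(methoxymethoxy)-4-(3-methylbut-2-en-1-yl)phenyl]methanol | COCOc1cc(CO)cc(OCOC)c1CC=C(C)C | intermediate
7 | 3,5-bis(methoxymethoxy)-4-(3-methylbut-2-en-1-yl)benzaldehyde | COCOc1cc(C=O)cc(OCOC)c1CC=C(C)C | intermediate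
8 | diethyl benzylphosphonate | CCOP(=O)(Cc1ccccc1)OCC | starting material
9 | 1,3-bis(methoxymethoxy)-2-(3-methylbut-2-en-1-yl)-5-[(E)-2-phenylethenyl]benzene | COCOc1cc(/C=C/c2ccccc2)cc(OCOC)c1CC=C(C)C | intermediate
10 | 2-(3-methylbut-2-en-1-yl)-5-[(E)-2-phenylethenyl]benzene-1,3-diol | CC(C)=CCc1c(O)cc(/C=C/c2ccccc2)cc1O | intermediate
11 | 2,4-dihydroxy-3-(3-methylbut-2-en-1-yl)-6-[(E)-2-phenylethenyl]benzaldehyde | CC(C)=CCc1c(O)cc(/C=C/c2ccccc2)c(C=O)c1O | intermediate
12 | 2-hydroxy-3-(3-methylbut-2-en-1-yl)-6-[(E)-2-phenylethenyl]-4-[tri(propan-2-yl)silyloxy]benzaldehyde | CC(C)=CCc1c(O[Si](C(C)C)(C(C)C)C(C)C)cc(/C=C/c2ccccc2)c(C=O)c1O | intermediate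
13 | 2-(hydroxymethyl)-6-(3-methylbut-2-en-1-yl)-3-[(E)-2-phenylethenyl]-5-[tri(propan-2-yl)silyloxy]phenol | CC(C)=CCc1c(O[Si](C(C)C)(C(C)C)C(C)C)cc(/C=C/c2ccccc2)c(CO)c1O | intermediate
14 | 4,4,5,5-tetramethyl-2-(2-methylprop-1-en-1-yl)-1,3,2-dioxaborolane | CC(C)=CB1OC(C)(C)C(C)(C)O1 | starting material
15 | 6-methylidene-2-(3-methylbut-2-en-1-yl)-5-[(E)-2-phenylethenyl]-3-[tri(propan-2-yl)silyloxy]cyclohexa-2,4-dien-1-one | C=C1C(=O)C(CC=C(C)C)=C(O[Si](C(C)C)(C(C)C)C(C)C)C=C1/C=C/c1ccccc1 | intermediate (not isolated)
16 | 2-[(3R)-2,2-dimethyl-8-(3-methylbut-2-en-1-yl)-5-[(E)-2-phenylethenyl]-7-[tri(propan-2-yl)silyloxy]-3,4-dihydro-2H-chromen-3-yl]-4,4,5,5-tetramethyl-1,3,2-dioxaborolane | CC(C)=CCc1c(O[Si](C(C)C)(C(C)C)C(C)C)cc(/C=C/c2ccccc2)c2c1OC(C)(C)[C@H](B1OC(C)(C)C(C)(C)O1)C2 | intermediate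
17 | (3R)-2,2-dimethyl-8-(3-methylbut-2-en-1-yl)-5-[(E)-2-phenylethenyl]-7-[tri(propan-2-yl)silyloxy]-3,4-dihydro-2H-chromen-3-ol | CC(C)=CCc1c(O[Si](C(C)C)(C(C)C)C(C)C)cc(/C=C/c2ccccc2)c2c1OC(C)(C)[C@H](O)C2 | intermediate
18 | (3R)-2,2-dimethyl-8-(3-methylbut-2-en-1-yl)-5-[(E)-2-phenylethenyl]-3,4-dihydro-2H-chromene-3,7-diol | CC(C)=CCc1c(O)cc(/C=C/c2ccccc2)c2c1OC(C)(C)[C@H](O)C2 | target

## Step count and least certain steps

Total: 12 steps. Longest linear sequence: 12 steps (1 to 18); 4, 8 and 14 are purchased.

**Step 10 (key step, proposed new method).** Three things may go wrong.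
- Loss of boron from the β-boryl cation instead of ring closure (ipso substitution), which would open the way to a prenyl-type side chain on C4a.
- Poor facial selectivity, because the alkene carries no hydrogen-bond handle and C4 has no substituent to lean on the catalyst.
- Slow reaction of the weakly nucleophilic alkenylboronate with a donor-stabilised quinone methide, leaving time for self-condensation through C6 or through the alkenes of a second molecule.

The fallback uses known chemistry and sets out from 12. Addition of excess 2-methylprop-1-enylmagnesium bromide (THF, 0 °C) should give 2-(1-hydroxy-3-methylbut-2-en-1-yl)-6-(3-methylbut-2-en-1-yl)-3-[(E)-2-phenylethenyl]-5-[tri(propan-2-yl)silyloxy]phenol F1. Warming F1 with catalytic pyridinium tosylate in toluene should dehydrate it to a vinyl quinone methide that closes by six-electron oxa-electrocyclisation to 2,2-dimethyl-8-(3-methylbut-2-en-1-yl)-5-[(E)-2-phenylethenyl]-7-[tri(propan-2-yl)silyloxy]-2H-chromene F2. Jacobsen epoxidation of the cis-disubstituted, conjugated chromene double bond follows, with (R,R)-(salen)MnCl (trivalent manganese; salen = N,N'-bis(3,5-di-tert-butylsalicylidene)cyclohexane-1,2-diamine), NaOCl and 4-phenylpyridine N-oxide in CH2Cl2 at 0 °C. By analogy with other 2,2-dimethylchromenes it should give the (3R,4R)-3,4-epoxy-2,2-dimethyl-8-(3-methylbut-2-en-1-yl)-5-[(E)-2-phenylethenyl]-7-[tri(propan-2-yl)silyloxy]chromane F3. LiEt3BH in THF at 0 °C should open F3 at the benzylic, less hindered C4 and return to the route at 17. The weak point of the detour is competition from the prenyl alkene in the epoxidation. It also dispenses with step 11 and so covers that step's one hazard, β-elimination of the ring oxygen from the boron ate complex.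

**Step 7.** Over-formylation at the second equivalent position, or a sluggish reaction next to the styryl group that leaves the intermediate benzylic alkoxide to condense with the ring of another molecule. The fallback sets out from 10 and replaces the phenoxide-directed hydroxymethylation and hydride transfer by an electrophilic aromatic substitution (Vilsmeier–Haack). Preformed (chloromethylene)dimethyliminium chloride in MeCN at 0 °C should attack the position para to one hydroxyl and ortho to the other, giving [2,4-dihydroxy-3-(3-methylbut-2-en-1-yl)-6-[(E)-2-phenylethenyl]phenyl]methylidene-dimethylammonium chloride F4. Hydrolysis of F4 with aqueous NaOAc comes back at 11.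

**Step 3.** Incomplete or misdirected metalation, because the lithium alkoxide consumes base, aggregates and offers a second, weaker directing group; O-allylation of the alkoxide is a further possibility. The fallback sets out from 3 and removes the free hydroxyl from the metalation. Silylation (TBSCl, imidazole, DMF) gives tert-butyl{[3,5-bis(methoxymethoxy)phenyl]methoxy}dimethylsilane F5. Lithiation of F5 with n-BuLi in THF at 0 °C, transmetalation with CuBr·SMe2 and allylation with 4 give tert-butyl{[3,5-bis(methoxymethoxy)-4-(3-methylbut-2-en-1-yl)phenyl]methoxy}dimethylsilane F6. Bu4NF in THF then returns to the route at 6, at the cost of two extra steps.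

## Further compounds

F1 | step 10 | 2-(1-hydroxy-3-methylbut-2-en-1-yl)-6-(3-methylbut-2-en-1-yl)-3-[(E)-2-phenylethenyl]-5-[tri(propan-2-yl)silyloxy]phenol (racemic at the carbinol) | CC(C)=CCc1c(O[Si](C(C)C)(C(C)C)C(C)C)cc(/C=C/c2ccccc2)c(C(O)C=C(C)C)c1O
F2 | step 10 | 2,2-dimethyl-8-(3-methylbut-2-en-1-yl)-5-[(E)-2-phenylethenyl]-7-[tri(propan-2-yl)silyloxy]-2H-chromene | CC(C)=CCc1c(O[Si](C(C)C)(C(C)C)C(C)C)cc(/C=C/c2ccccc2)c2c1OC(C)(C)C=C2
F3 | step 10 | (3R,4R)-3,4-epoxy-2,2-dimethyl-8-(3-methylbut-2-en-1-yl)-5-[(E)-2-phenylethenyl]-7-[tri(propan-2-yl)silyloxy]chromane | CC(C)=CCc1c(O[Si](C(C)C)(C(C)C)C(C)C)cc(/C=C/c2ccccc2)c2c1OC(C)(C)[C@@H]3O[C@H]23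
F4 | step 7 | [2,4-dihydroxy-3-(3-methylbut-2-en-1-yl)-6-[(E)-2-phenylethenyl]phenyl]methylidene-dimethylammonium chloride | CC(C)=CCc1c(O)cc(/C=C/c2ccccc2)c(C=[N+](C)C)c1O.[Cl-]
F5 | step 3 | tert-butyl{[3,5-bis(methoxymethoxy)phenyl]methoxy}dimethylsilane | COCOc1cc(CO[Si](C)(C)C(C)(C)C)cc(OCOC)c1
F6 | step 3 | tert-butyl{[3,5-bis(methoxymethoxy)-4-(3-methylbut-2-en-1-yl)phenyl]methoxy}dimethylsilane | COCOc1cc(CO[Si](C)(C)C(C)(C)C)cc(OCOC)c1CC=C(C)C
A1 | alternative 1 | (3R)-3-[tert-butyl(dimethyl)silyloxy]-2,2-dimethyl-8-(3-methylbut-2-en-1-yl)-5-[(E)-2-phenylethenyl]-2,3,4,4a,5,6-hexahydro-7H-chromen-7-one (mixture of C4a and C5 epimers) | CC(C)=CCC1=C2OC(C)(C)[C@H](O[Si](C)(C)C(C)(C)C)CC2C(/C=C/c2ccccc2)CC1=O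
A2 | alternative 1 | (3E,5R)-5-[tert-butyl(dimethyl)silyloxy]-6,6-dimethyl-3-[(2E)-3-phenylprop-2-en-1-ylidene]oxan-2-one | O=C1OC(C)(C)[C@H](O[Si](C)(C)C(C)(C)C)C/C1=C\C=C\c1ccccc1
A3 | alternative 1 | 6-methylhept-5-en-2-one (sulcatone) | CC(C)=CCCC(C)=O
A4 | alternative 2 | 3-({2-[(4R)-2,2-dimethyl-1,3-dioxolan-4-yl]propan-2-yl}oxy)-2-(3-methylbut-2-en-1-yl)-5-[(E)-2-phenylethenyl]phenol | CC(C)=CCc1c(O)cc(/C=C/c2ccccc2)cc1OC(C)(C)[C@H]1COC(C)(C)O1
A5 | alternative 2 | 3-[(E)-2-phenylethenyl]cyclobut-2-en-1-one | O=C1CC(/C=C/c2ccccc2)=C1
A6 | alternative 2 | (4R)-2,2-dimethyl-4-{2-[(5-methylhex-4-en-1-yn-1-yl)oxy]propan-2-yl}-1,3-dioxolane | CC(C)=CCC#COC(C)(C)[C@H]1COC(C)(C)O1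
A7 | alternative 3 | (3R)-3-[tert-butyl(dimethyl)silyloxy]-2,2-dimethyl-8-(3-methylbut-2-en-1-yl)-5-[(E)-2-phenylethenyl]-3,4-dihydro-2H-chromen-7-ol | CC(C)=CCc1c(O)cc(/C=C/c2ccccc2)c2c1OC(C)(C)[C@H](O[Si](C)(C)C(C)(C)C)C2
A8 | alternative 3 | (1E)-6-{(5R)-5-[tert-butyl(dimethyl)silyloxy]-6,6-dimethyloxan-2-ylidene}-9-methyl-1-phenyldeca-1,8-diene-3,5-dione | CC(C)=CCC(C(=O)CC(=O)/C=C/c1ccccc1)=C1CC[C@@H](O[Si](C)(C)C(C)(C)C)C(C)(C)O1
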